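**Plan**
Numbering: decalin C1 (quaternary, CH3 and acyl), C2 (dienyl C1''–C5''), C3=C4, C4a, C5, C6 (CH3), C7, C8, C8a. Ring A = C1–C4, C4a, C8a. Ring B = C4a–C8a. Ring C = tetramic acid N1'–C5'.
Enabling feature: C2 holds two alkenyl arms, C3=C4 inside ring A and the dienyl chain outside. A C2 with two vinyl groups is therefore a prochiral stand-in that becomes stereogenic when C3=C4 closes.
Cuts, in retrosynthetic order: C3'–C4' (Dieckmann), N1'–C2' (aminolysis), CO–CH2 (aldol); C2''–C3'' (Suzuki), C1''=C2'' (cross-metathesis); C3=C4 (ring-closing metathesis); C1–CH3, C4=CH2, C8a–C1 (Michael), C4a=C8a (metathesis).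
Forward order: ring B from (R)-citronellal, side chain joined at C8a, ring A closed, diene built, ring C closed last.
Stereochemistry: C6 from (R)-citronellal; C8a by axial Michael attack cis to C6–CH3; C4a by equilibration; C1 by allylic-strain-controlled methylation; C2 by selection between the two vinyl groups; C5' and the carbinol carbon from L-threonine.

Key step: step 9

Remark on the chemistry: read from the SMILES, the decalin is trans-fused with the C1 and C6 methyl groups axial and the C2 dienyl group pseudoequatorial, trans to the acyl group (1R,2R,4aR,6R,8aS; 5'S and carbinol R as in L-threonine); the enol drawn stands for the equilibrating tautomers of the 3-acyltetramic acid.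

Step 1
Reactants: 1 (R)-citronellal
Product: 3 (4R)-4,8-dimethylnon-7-enal, via enol ether 2 (not isolated)
Conditions: Ph3P(CH2OMe)Cl, KOt-Bu, THF, 0 °C; then 2 M HCl, rt
Reagents that add atoms: (methoxymethyl)triphenylphosphonium chloride, COC[P+](c1ccccc1)(c1ccccc1)c1ccccc1.[Cl-]; water, O
Why: Wittig methoxymethylenation followed by acid hydrolysis of the enol ether is the standard one-carbon homologation of an aldehyde; it adds the future C4 and leaves the C6 stereocentre, which is not α to a carbonyl group, untouched.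

Step 2
Reactants: 3 (4R)-4,8-dimethylnon-7-enal
Product: 4 (4R)-4,8-dimethyl-2-methylidenenon-7-enal
Conditions: 37% aq. CH2O, pyrrolidine (10 mol %), EtCO2H (10 mol %), i-PrOH, 45 °C
Reagents that add atoms: formaldehyde, C=O
Why: Amine-catalysed Mannich condensation and elimination (α-methylenation of an aldehyde) turns the α-CH2 group, the future C4a, into a 2-substituted acrolein and creates no stereocentre.

Step 3
Reactants: 4 (4R)-4,8-dimethyl-2-methylidenenon-7-enal
Product: 5 (5R)-5-methylcyclohex-1-ene-1-carbaldehyde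
Conditions: second-generation Grubbs catalyst (2 mol %), CH2Cl2 (0.02 M), 40 °C
Reagents that add atoms: none
Why: Ring-closing metathesis of the acrolein-type methylene group with the trisubstituted chain end expels 2-methylpropene and closes ring B, a closure that is routine for the five-membered lower homologue, and it places the double bond at C4a=C8a without the regioisomer problem of enolising 3-methylcyclohexanone.

Step 4
Reactants: 6 (2E)-penta-2,4-dien-1-ol
Product: 8 methyl 3-ethenylpent-4-enoate, via ketene acetal 7 (not isolated)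
Conditions: MeC(OMe)3 (5 equiv), EtCO2H (5 mol %), toluene, 110 °C, MeOH distilled off
Reagents that add atoms: trimethyl orthoacetate, CC(OC)(OC)OC
Why: Johnson–Claisen rearrangement: the [3,3] shift of ketene acetal 7 forms the C1–C2 bond at C3 of the dienol, so that C2 ends up with two identical vinyl groups and is not stereogenic.

Step 5
Reactants: 5 (5R)-5-methylcyclohex-1-ene-1-carbaldehyde; 8 methyl 3-ethenylpent-4-enoate
Product: 10 methyl 3-ethenyl-2-[(1S,4R)-2-formyl-4-methylcyclohexyl]pent-4-enoate (epimers at C1 and C4a), via lithium enolate 9 (not isolated)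
Conditions: 8, LiN(i-Pr)2 (1.0 equiv), THF, −78 °C; cannulated into 5 + Al(OC6H3-2,6-Ph2)3 (1.1 equiv, made from AlMe3 and 2,6-diphenylphenol in toluene), −78 °C; 1 M HCl
Reagents that add atoms: none
Why: Michael addition of an ester enolate to an enal whose carbonyl group is buried by the bulky aluminium phenoxide, so that only the β-carbon C8a is open; axial attack on the half-chair of 5 with the C6 methyl group pseudoequatorial places the new C8a–C1 bond cis to that methyl group (8aS), while C1 and C4a remain mixtures that are settled in steps 6 and 8.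

Step 6
Reactants: 10 methyl 3-ethenyl-2-[(1S,4R)-2-formyl-4-methylcyclohexyl]pent-4-enoate
Product: 11 methyl 3-ethenyl-2-[(1S,2S,4R)-2-formyl-4-methylcyclohexyl]pent-4-enoate (epimers at C1)
Conditions: DBU (0.3 equiv), CH2Cl2, rt
Reagents that add atoms: none
Why: Base-catalysed epimerisation α to the aldehyde: the cis isomer must put either the branched C8a side chain axial or the formyl group 1,3-diaxial to the C6 methyl group, so equilibrium should lie on the trans isomer with the C4a and C8a substituents equatorial and the C6 methyl group axial.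

Step 7
Reactants: 11 methyl 3-ethenyl-2-[(1S,2S,4R)-2-formyl-4-methylcyclohexyl]pent-4-enoate
Product: 12 methyl 3-ethenyl-2-[(1S,2R,4R)-2-ethenyl-4-methylcyclohexyl]pent-4-enoate (epimers at C1)
Conditions: Ph3PCH3Br, KOt-Bu, THF, 0 °C
Reagents that add atoms: methyltriphenylphosphonium bromide, C[P+](c1ccccc1)(c1ccccc1)c1ccccc1.[Br-]
Why: Wittig methylenation converts the formyl group into the C4a vinyl group (C4 plus the CH2 lost later as ethene), the hindered ester is inert to the ylide, and any α-epimerisation only returns the favoured trans isomer.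

Step 8
Reactants: 12 methyl 3-ethenyl-2-[(1S,2R,4R)-2-ethenyl-4-methylcyclohexyl]pent-4-enoate
Product: 14 methyl (2R)-3-ethenyl-2-[(1S,2R,4R)-2-ethenyl-4-methylcyclohexyl]-2-methylpent-4-enoate, via lithium enolate 13 (not isolated)
Conditions: LiN(i-Pr)2, THF–DMPU, −78 to −40 °C; MeI, −78 °C
Reagents that add atoms: iodomethane, CI
Why: Alkylation of an ester enolate under allylic 1,3-strain control: with H8a eclipsing the enolate C=C bond, the equatorial C4a vinyl group covers one face of C1 and iodomethane enters from the open C8 side, which erases the C1 mixture and should give the (R)-configured quaternary centre.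

Step 9
Reactants: 14 methyl (2R)-3-ethenyl-2-[(1S,2R,4R)-2-ethenyl-4-methylcyclohexyl]-2-methylpent-4-enoate
Product: 15 methyl (1R,2R,4aR,6R,8aS)-2-ethenyl-1,6-dimethyl-1,2,4a,5,6,7,8,8a-octahydronaphthalene-1-carboxylate
Conditions: second-generation Grubbs catalyst (5 mol %), 1,4-benzoquinone (10 mol %), CH2Cl2 (0.002 M), 40 °C, argon sparge
Reagents that add atoms: none
Why: The ruthenium alkylidene loads on the least hindered alkene, the C4a vinyl group, adds [2+2] to one C2 vinyl group and cycloreverts, so that C3=C4 forms and ethene leaves; this is a diastereotopic-group-selective ring-closing metathesis of a prochiral triene, a known reaction type. Ring A closes as a six-membered ring with a cis alkene from a 1,7-diene, and since the two C2 vinyl groups form a 1,4-diene and cannot close on each other, no other ring is possible. The trans-diequatorial C4a and C8a bonds of ring B fix the chair-like shape of the forming ring, with C1–CH3 axial and CO2Me equatorial. A metallacyclobutane built on the face of that axial methyl group would be 1,3-diaxial to it, so it should form on the opposite face, where its axial bond at C4 is 1,3-diaxial to the pseudoaxial site of C2. Only hydrogen fits that site, so the vinyl group left behind is pseudoequatorial and trans to the ester, which is (2R). The step needs this group selection and no oligomerisation: high dilution, removal of ethene and the hindered position of the remaining vinyl group next to quaternary C1 secure the latter, and because the unstrained cyclohexene does not reopen, the kinetic selection is retained.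

Step 10
Reactants: 15 methyl (1R,2R,4aR,6R,8aS)-2-ethenyl-1,6-dimethyl-1,2,4a,5,6,7,8,8a-octahydronaphthalene-1-carboxylate
Product: 16 methyl (1R,2R,4aR,6R,8aS)-1,6-dimethyl-2-[(E)-2-(4,4,5,5-tetramethyl-1,3,2-dioxaborolan-2-yl)ethenyl]-1,2,4a,5,6,7,8,8a-octahydronaphthalene-1-carboxylate
Conditions: vinylboronic acid pinacol ester (3 equiv), second-generation Hoveyda–Grubbs catalyst (10 mol %), 1,4-benzoquinone (10 mol %), CH2Cl2, 40 °C
Reagents that add atoms: 2-ethenyl-4,4,5,5-tetramethyl-1,3,2-dioxaborolane, C=CB1OC(C)(C)C(C)(C)O1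
Why: Cross-metathesis of the only terminal alkene with a vinylboronate gives the (E)-alkenylboronate, the unstrained cis-cyclohexene of ring A stays out of the reaction, and C2 never becomes α to a carbonyl group, so that it cannot epimerise.

Step 11
Reactants: 16 the (E)-alkenylboronate
Product: 17 methyl (1R,2R,4aR,6R,8aS)-1,6-dimethyl-2-[(1E,3E)-penta-1,3-dien-1-yl]-1,2,4a,5,6,7,8,8a-octahydronaphthalene-1-carboxylate
Conditions: (E)-1-bromoprop-1-ene (3 equiv), Pd(PPh3)4 (5 mol %), K2CO3, THF–H2O, 50 °C, sealed tube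
Reagents that add atoms: (E)-1-bromoprop-1-ene, C/C=C/Br
Why: Suzuki–Miyaura coupling at zerovalent palladium joins the two alkenyl partners with retention of both geometries, which defines the (1E,3E)-diene, and the hindered methyl ester survives aqueous carbonate.

Step 12
Reactants: 17 the dienyl ester
Product: 18 [(1R,2R,4aR,6R,8aS)-1,6-dimethyl-2-[(1E,3E)-penta-1,3-dien-1-yl]-1,2,4a,5,6,7,8,8a-octahydronaphthalen-1-yl]methanol
Conditions: LiAlH4, THF, 0 to 40 °C; aqueous work-up
Reagents that add atoms: none
Why: Hydride reduction of the neopentyl ester needs the small and strong LiAlH4, which leaves isolated and conjugated C=C bonds alone.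

Step 13
Reactants: 18 the neopentyl alcohol
Product: 19 (1R,2R,4aR,6R,8aS)-1,6-dimethyl-2-[(1E,3E)-penta-1,3-dien-1-yl]-1,2,4a,5,6,7,8,8a-octahydronaphthalene-1-carbaldehyde
Conditions: Dess–Martin periodinane, CH2Cl2, 0 °C to rt
Reagents that add atoms: none
Why: Dess–Martin oxidation gives the aldehyde under mild conditions, and as it has no α-hydrogen no epimerisation is possible.

Step 14
Reactants: 19 the decalin aldehyde
Product: 20 S-tert-butyl 3-[(1R,2R,4aR,6R,8aS)-1,6-dimethyl-2-[(1E,3E)-penta-1,3-dien-1-yl]-1,2,4a,5,6,7,8,8a-octahydronaphthalen-1-yl]-3-hydroxypropanethioate (carbinol epimers)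
Conditions: S-tert-butyl ethanethioate, LiN(i-Pr)2, THF, −78 °C; then 19; sat. aq. NH4Cl
Reagents that add atoms: S-tert-butyl ethanethioate, CC(=O)SC(C)(C)C
Why: Aldol addition of the small lithium thioacetate enolate reaches the neopentyl aldehyde where a Claisen condensation on ester 17 would not, and the new carbinol centre forms as a mixture that is removed in step 15.

Step 15
Reactants: 20 the β-hydroxy thioester
Product: 21 S-tert-butyl 3-[(1R,2R,4aR,6R,8aS)-1,6-dimethyl-2-[(1E,3E)-penta-1,3-dien-1-yl]-1,2,4a,5,6,7,8,8a-octahydronaphthalen-1-yl]-3-oxopropanethioate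
Conditions: Dess–Martin periodinane, CH2Cl2, rt
Reagents that add atoms: none
Why: Dess–Martin oxidation of a β-hydroxy thioester to the β-keto thioester proceeds without retro-aldol cleavage and spares the sulfur and the triene.

Step 16
Reactants: 21 the β-keto thioester; 22 L-threonine methyl ester hydrochloride
Product: 23 methyl (2S,3R)-2-{3-[(1R,2R,4aR,6R,8aS)-1,6-dimethyl-2-[(1E,3E)-penta-1,3-dien-1-yl]-1,2,4a,5,6,7,8,8a-octahydronaphthalen-1-yl]-3-oxopropanamido}-3-hydroxybutanoate
Conditions: AgOCOCF3 (1.2 equiv), Et3N (2.5 equiv), THF, 0 °C to rt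
Reagents that add atoms: none
Why: Silver-promoted aminolysis of a thioester: the thiophilic silver salt activates the tert-butyl thioester so that the amine of the threonine ester is acylated faster than its secondary hydroxyl group, and both threonine stereocentres are carried over unchanged.

Step 17
Reactants: 23 the β-keto amide
Product: 24 target, (5S)-3-{[(1R,2R,4aR,6R,8aS)-1,6-dimethyl-2-[(1E,3E)-penta-1,3-dien-1-yl]-1,2,4a,5,6,7,8,8a-octahydronaphthalen-1-yl]carbonyl}-4-hydroxy-5-[(1R)-1-hydroxyethyl]-1,5-dihydro-2H-pyrrol-2-one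
Conditions: NaOMe (2 equiv), MeOH, rt, short contact; then 1 M HCl
Reagents that add atoms: none
Why: Lacey–Dieckmann cyclisation: the β-keto amide enolate attacks the methyl ester (5-exo-trig) and closes ring C, a short exposure to methoxide limits epimerisation at C5', and the free hydroxyl group, present as alkoxide, is no leaving group.

**Compound list**
1 | (R)-citronellal, (3R)-3,7-dimethyloct-6-enal | O=CC[C@H](C)CCC=C(C)C | starting material
2 | (4R)-1-methoxy-4,8-dimethylnona-1,7-diene (E/Z) | COC=CC[C@H](C)CCC=C(C)C | intermediate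
3 | (4R)-4,8-dimethylnon-7-enal | O=CCC[C@H](C)CCC=C(C)C | intermediate
4 | (4R)-4,8-dimethyl-2-methylidenenon-7-enal | O=CC(=C)C[C@H](C)CCC=C(C)C | intermediate
5 | (5R)-5-methylcyclohex-1-ene-1-carbaldehyde | O=CC1=CCC[C@@H](C)C1 | intermediate
6 | (2E)-penta-2,4-dien-1-ol | C=C/C=C/CO | starting material
7 | 1-methoxy-1-[(2E)-penta-2,4-dien-1-yloxy]ethene | C=C(OC)OC/C=C/C=C | intermediate
8 | methyl 3-ethenylpent-4-enoate | COC(=O)CC(C=C)C=C | intermediate
9 | lithium enolate of 8 | [Li+].[O-]C(OC)=CC(C=C)C=C | intermediate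
10 | methyl 3-ethenyl-2-[(1S,4R)-2-formyl-4-methylcyclohexyl]pent-4-enoate (C1 and C4a epimers) | O=CC1C[C@H](C)CC[C@@H]1C(C(C=C)C=C)C(=O)OC | intermediate
11 | methyl 3-ethenyl-2-[(1S,2S,4R)-2-formyl-4-methylcyclohexyl]pent-4-enoate (C1 epimers) | O=C[C@H]1C[C@H](C)CC[C@@H]1C(C(C=C)C=C)C(=O)OC | intermediate
12 | methyl 3-ethenyl-2-[(1S,2R,4R)-2-ethenyl-4-methylcyclohexyl]pent-4-enoate (C1 epimers) | C=C[C@H]1C[C@H](C)CC[C@@H]1C(C(C=C)C=C)C(=O)OC | intermediate
13 | lithium enolate of 12 | C=C[C@H]1C[C@H](C)CC[C@@H]1C(C(C=C)C=C)=C([O-])OC.[Li+] | intermediate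
14 | methyl (2R)-3-ethenyl-2-[(1S,2R,4R)-2-ethenyl-4-methylcyclohexyl]-2-methylpent-4-enoate | C=C[C@H]1C[C@H](C)CC[C@@H]1[C@@](C(C=C)C=C)(C)C(=O)OC | intermediate
15 | methyl (1R,2R,4aR,6R,8aS)-2-ethenyl-1,6-dimethyl-1,2,4a,5,6,7,8,8a-octahydronaphthalene-1-carboxylate | C=C[C@@H]1C=C[C@H]2C[C@H](C)CC[C@@H]2[C@@]1(C)C(=O)OC | intermediate
16 | (E)-alkenyl pinacol boronate of 15 | CC1(C)OB(/C=C/[C@@H]2C=C[C@H]3C[C@H](C)CC[C@@H]3[C@@]2(C)C(=O)OC)OC1(C)C | intermediate
17 | methyl (1R,2R,4aR,6R,8aS)-1,6-dimethyl-2-[(1E,3E)-penta-1,3-dien-1-yl]-octahydronaphthalene-1-carboxylate | C/C=C/C=C/[C@@H]1C=C[C@H]2C[C@H](C)CC[C@@H]2[C@@]1(C)C(=O)OC | intermediate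
18 | corresponding C1 hydroxymethyl compound | C/C=C/C=C/[C@@H]1C=C[C@H]2C[C@H](C)CC[C@@H]2[C@@]1(C)CO | intermediate
19 | corresponding C1 carbaldehyde | C/C=C/C=C/[C@@H]1C=C[C@H]2C[C@H](C)CC[C@@H]2[C@@]1(C)C=O | intermediate
20 | β-hydroxy S-tert-butyl thioester (carbinol epimers) | C/C=C/C=C/[C@@H]1C=C[C@H]2C[C@H](C)CC[C@@H]2[C@@]1(C)C(O)CC(=O)SC(C)(C)C | intermediate
21 | β-keto S-tert-butyl thioester | C/C=C/C=C/[C@@H]1C=C[C@H]2C[C@H](C)CC[C@@H]2[C@@]1(C)C(=O)CC(=O)SC(C)(C)C | intermediate
22 | L-threonine methyl ester hydrochloride | C[C@@H](O)[C@H](N)C(=O)OC.Cl | starting material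
23 | β-keto amide of L-threonine methyl ester | C/C=C/C=C/[C@@H]1C=C[C@H]2C[C@H](C)CC[C@@H]2[C@@]1(C)C(=O)CC(=O)N[C@H](C(=O)OC)[C@@H](C)O | intermediate
24 | CNP0298257.3 | C/C=C/C=C/[C@@H]1C=C[C@H]2C[C@H](C)CC[C@@H]2[C@@]1(C)C(=O)C1=C(O)[C@H]([C@@H](C)O)NC1=O | target

**Count**
Total: 17 steps. Longest linear sequence: 16 steps (steps 1–3 and 5–17); step 4 is the side branch.

**Steps most likely to fail**

Step 5. The enolate may attack the carbonyl carbon or deprotonate the γ-position of the complexed enal instead of adding in conjugate fashion. Facial control by the remote C6 methyl group may also be weak.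
- The fallback forms C8a–C1 intramolecularly and sets out from 5 and 8.
- Luche reduction of 5 (NaBH4, CeCl3) gives [(5R)-5-methylcyclohex-1-en-1-yl]methanol F1.
- Saponification of 8 (LiOH) gives 3-ethenylpent-4-enoic acid F2.
- Steglich esterification joins the two to [(5R)-5-methylcyclohex-1-en-1-yl]methyl 3-ethenylpent-4-enoate F3.
- Ireland–Claisen rearrangement (LiN(i-Pr)2, Me3SiCl, −78 °C to rt) makes the bond through a cyclic transition state on the same axial trajectory. It leaves an exocyclic methylene group at C4a in 3-ethenyl-2-[(1R,4R)-4-methyl-2-methylidenecyclohexyl]pent-4-enoic acid F4.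
- Me3SiCHN2 gives its methyl ester F5.
- m-CPBA (1 equiv) epoxidises the more electron-rich 1,1-disubstituted alkene to methyl 3-ethenyl-2-[(4R,7R)-7-methyl-1-oxaspiro[2.5]octan-4-yl]pent-4-enoate F6.
- Meinwald rearrangement (BF3·OEt2, −78 °C) gives the aldehyde, and the route is rejoined at 10.

Step 8. Enolisation of the doubly branched ester may be slow, and facial selectivity may be poor if a second enolate rotamer reacts.
- The fallback brings the methyl group in with the donor, so that the quaternary centre is set while C8a–C1 forms. It sets out from 8 and 5.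
- Methylation of 8 (LiN(i-Pr)2, MeI) gives methyl 3-ethenyl-2-methylpent-4-enoate F7.
- LiN(i-Pr)2 and t-BuMe2SiCl give its tert-butyldimethylsilyl ketene acetal F8.
- Mukaiyama–Michael addition to 5, held by the same Al(OC6H3-2,6-Ph2)3, should pass through an open antiperiplanar transition state. In it the small methyl group lies over ring B and the divinylmethyl group lies beside H8a.
- Acid work-up and DBU, now with a stronger trans preference next to a quaternary carbon, give methyl (2R)-3-ethenyl-2-[(1S,2S,4R)-2-formyl-4-methylcyclohexyl]-2-methylpent-4-enoate F9.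
- Wittig methylenation rejoins the route at 14.

Step 9. Discrimination between the two vinyl groups may be insufficient, that is, closure may occur with the spectator vinyl group pseudoaxial. Intermolecular metathesis may also compete.
- The fallback keeps the same ring closure but changes the oxidation level at C1. The equatorial neighbour of C2 then becomes a bulky tetrahedral group that sits close to a pseudoaxial vinyl group and farther from a pseudoequatorial one. It sets out from 14.
- LiAlH4 gives (2R)-3-ethenyl-2-[(1S,2R,4R)-2-ethenyl-4-methylcyclohexyl]-2-methylpent-4-en-1-ol F10.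
- i-Pr3SiOTf and 2,6-lutidine give its triisopropylsilyl ether F11.
- Ring-closing metathesis as in step 9 gives {[(1R,2R,4aR,6R,8aS)-2-ethenyl-1,6-dimethyl-1,2,4a,5,6,7,8,8a-octahydronaphthalen-1-yl]methoxy}tri(propan-2-yl)silane F12.
- Cross-metathesis as in step 10 gives the (E)-alkenyl pinacol boronate F13.
- Suzuki coupling as in step 11 gives the (1E,3E)-pentadienyl silyl ether F14.
- Bu4NF rejoins the route at 18.

**Further compounds**
F1 | step 5 | [(5R)-5-methylcyclohex-1-en-1-yl]methanol | OCC1=CCC[C@@H](C)C1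
F2 | step 5 | 3-ethenylpent-4-enoic acid | OC(=O)CC(C=C)C=C
F3 | step 5 | [(5R)-5-methylcyclohex-1-en-1-yl]methyl 3-ethenylpent-4-enoate | C=CC(C=C)CC(=O)OCC1=CCC[C@@H](C)C1
F4 | step 5 | 3-ethenyl-2-[(1R,4R)-4-methyl-2-methylidenecyclohexyl]pent-4-enoic acid (C1 epimers) | C=C1C[C@H](C)CC[C@@H]1C(C(C=C)C=C)C(=O)O
F5 | step 5 | methyl 3-ethenyl-2-[(1R,4R)-4-methyl-2-methylidenecyclohexyl]pent-4-enoate (C1 epimers) | C=C1C[C@H](C)CC[C@@H]1C(C(C=C)C=C)C(=O)OC
F6 | step 5 | methyl 3-ethenyl-2-[(4R,7R)-7-methyl-1-oxaspiro[2.5]octan-4-yl]pent-4-enoate (spiro and C1 epimers) | C1OC12C[C@H](C)CC[C@@H]2C(C(C=C)C=C)C(=O)OC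
F7 | step 8 | methyl 3-ethenyl-2-methylpent-4-enoate | COC(=O)C(C)C(C=C)C=C
F8 | step 8 | tert-butyl[(3-ethenyl-1-methoxy-2-methylpenta-1,4-dien-1-yl)oxy]dimethylsilane (E/Z) | COC(O[Si](C)(C)C(C)(C)C)=C(C)C(C=C)C=C
F9 | step 8 | methyl (2R)-3-ethenyl-2-[(1S,2S,4R)-2-formyl-4-methylcyclohexyl]-2-methylpent-4-enoate | O=C[C@H]1C[C@H](C)CC[C@@H]1[C@@](C(C=C)C=C)(C)C(=O)OC
F10 | step 9 | (2R)-3-ethenyl-2-[(1S,2R,4R)-2-ethenyl-4-methylcyclohexyl]-2-methylpent-4-en-1-ol | C=C[C@H]1C[C@H](C)CC[C@@H]1[C@@](C(C=C)C=C)(C)CO
F11 | step 9 | triisopropylsilyl ether of F10 | C=C[C@H]1C[C@H](C)CC[C@@H]1[C@@](C(C=C)C=C)(C)CO[Si](C(C)C)(C(C)C)C(C)C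
F12 | step 9 | {[(1R,2R,4aR,6R,8aS)-2-ethenyl-1,6-dimethyl-1,2,4a,5,6,7,8,8a-octahydronaphthalen-1-yl]methoxy}tri(propan-2-yl)silane | C=C[C@@H]1C=C[C@H]2C[C@H](C)CC[C@@H]2[C@@]1(C)CO[Si](C(C)C)(C(C)C)C(C)C
F13 | step 9 | (E)-alkenyl pinacol boronate of F12 | CC1(C)OB(/C=C/[C@@H]2C=C[C@H]3C[C@H](C)CC[C@@H]3[C@@]2(C)CO[Si](C(C)C)(C(C)C)C(C)C)OC1(C)C
F14 | step 9 | (1E,3E)-pentadienyl triisopropylsilyl ether | C/C=C/C=C/[C@@H]1C=C[C@H]2C[C@H](C)CC[C@@H]2[C@@]1(C)CO[Si](C(C)C)(C(C)C)C(C)C
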